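The earlier runs and the new flask were computed on assumed constants; scatter was added.

Thursday's run had more E than Wednesday's and lost more J by 5.00 min, 41.9% of the charge against 24.2%.

| flask | J | D | E | remark | time |
|---|---|---|---|---|---|
| Wednesday's | 0.30 M | 90 mM (held) | 1.6 mM | run made earlier |  |
| Thursday's | 0.30 M | 90 mM (held) | 3.6 mM | run made earlier |  |
| flask | 0.30 M | 90 mM (held) | 2.4 mM |  | 5.0 min |

| run | time / min | Z / % | J / % |
|---|---|---|---|
| Wednesday's | 0.417 | 0.8 | 99.4 |
| Wednesday's | 0.667 | 1.3 | 99.2 |
| Wednesday's | 1.00 | 2.1 | 97.3 |
| Wednesday's | 1.33 | 2.8 | 95.7 |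
| Wednesday's | 2.00 | 5.6 | 91.9 |
| Wednesday's | 3.00 | 9.2 | 85.5 |
| Wednesday's | 5.00 | 14.1 | 75.8 |
| Thursday's | 0.250 | 1.0 | 100.8 |
| Thursday's | 0.833 | 3.6 | 95.8 |
| Thursday's | 1.33 | 5.9 | 90.2 |
| Thursday's | 2.00 | 9.8 | 83.7 |
| Thursday's | 3.00 | 14.8 | 75.3 |
| Thursday's | 4.00 | 20.9 | 65.3 |
| Thursday's | 5.00 | 24.5 | 58.1 |

(readings scatter by 0.5 percentage points)

- at the start none of D is in solution

- how much Z there is at 5.0 min, in percent of the J charged
- the change that raises the amount of Z at 5.0 min, in percent of the J charged most ("none" if none brings more than 2 percentage points) (summer / midnight / dawn / none)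
- amount of Z at 5.0 min, in percent of the J charged, after midnight

- summer: doubling the amount of E, all else as stated
- midnight: doubling the transfer coefficient of D, all else as stated
- dawn: doubling the saturation concentration of D, all else as stated

First I asked where the lost J went. I defined the Z share (the selectivity) as Z present per J lost, each as a fraction of the charge. It read 0.583 on Wednesday and 0.585 on Thursday. So E had not visibly moved the split, and the other 0.417 of Wednesday's lost J stood in no reading.

Next I asked how much J the flask would lose. From Wednesday to Thursday, E rose 2.25 times and the loss 1.73 times, so between these two runs, at the same J and D and at the same time, the loss read as E to the power 0.677. The flask's E was 1.50 times Wednesday's. I therefore reckoned a loss of 31.8% and, through the share, Z at 18.6%.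

Last I asked which change paid. Stretching the same power beyond Thursday's E, summer gave 29.7%. D was the same in both runs, so I had no number for midnight or dawn.

The forecast gave 19%, by another fit than mine, then 22% after midnight and dawn as best: “That order is untested because D never varied, but dawn is the likely best.”

The flask gave 19.1%, and 23.2% after midnight. The gains were 9.3 percentage points for summer, 4.2 points for midnight and 14 points for dawn, so dawn was best.

    Z ⇌ G (K = 0.780, k = 1.17 min⁻¹)
    J + E → X (k = 0.205 M⁻¹ min⁻¹)
    D ⇌ Q, rate k3*(csat - [Q]) (kL = 0.888 min⁻¹)
    J + Q + E → E + Z (k = 711 M⁻² min⁻¹)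

In the flask, Z and G relaxed by their own step with a half-life of 0.260 min, short against 5.0 min. At 5.00 min the flask had lost 32.3% of its J, and the share turned that into 18.8% Z. The neighbouring flask was charged with a quarter of the J, 0.075 M. It lost 41.3% of its own charge, and the share turned that into 24.1% Z. That neighbouring flask held 24.4% Z.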